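## Retrosynthetic overview

1. Enone: Claisen–Schmidt condensation of the ring A methyl ketone with 4-hydroxybenzaldehyde, in the same pot as cleavage of the acetate and pivalate esters (last step).
2. C2=C3 and C4–C7: cross-metathesis of a propenyl group with (S)-1-phenylhex-5-en-3-ol; C5 comes from Brown allylboration of 3-phenylpropanal.
3. C1 (diarylmethine), key step: aromatic Claisen rearrangement of an aryl (R)-1-methyl-3-arylallyl ether placed on the oxygen next to the acetyl group. Ring A is dearomatised to an ortho-dienone and the C–O stereocentre is transferred 1,3 to carbon.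
4. Ether: Mitsunobu inversion of an (S,E)-4-arylbut-3-en-2-ol (from 4-acetoxystyrene and (S)-but-3-en-2-ol by cross-metathesis) with 4-O-pivaloyl-2,4-dihydroxy-6-methoxyacetophenone.
5. Rings: none is built. All four benzene rings are bought; ring A is only dearomatised and re-aromatised in the key step.

Assumption: 1-(2,4-dihydroxy-6-methoxyphenyl)ethan-1-one, (S)-but-3-en-2-ol (≥98% ee) and (+)-Ipc2B(allyl) solution are taken as catalogue items.

Abbreviations: Piv = pivaloyl; Ipc = isopinocampheyl; DIAD = diisopropyl azodicarboxylate; H2IMes = 1,3-bis(2,4,6-trimethylphenyl)imidazolidin-2-ylidene; MOM = methoxymethyl. Ring A positions carry primes (C1′ bears the acetyl group); the heptenyl chain is numbered C1–C7 from the diarylmethine carbon.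

## Route

Step 1
Reactants: 1 1-(2,4-dihydroxy-6-methoxyphenyl)ethan-1-one
Product: 2 4-acetyl-3-hydroxy-5-methoxyphenyl pivalate
Conditions: PivCl (1.05 equiv), Et3N (1.2 equiv), CH2Cl2, 0 °C, 1 h
Reagents that add atoms: pivaloyl chloride, CC(C)(C)C(=O)Cl
Why: Selective O-acylation works because the 2-hydroxyl is locked in a hydrogen bond to the acetyl carbonyl, so one equivalent of acid chloride esterifies only the free 4-hydroxyl and leaves the 2-hydroxyl as the single phenol for the later etherification.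

Step 2
Reactants: 3 4-ethenylphenyl acetate (4-acetoxystyrene, 2.5 equiv); 4 (S)-but-3-en-2-ol
Product: 5 4-[(1E,3S)-3-hydroxybut-1-en-1-yl]phenyl acetate
Conditions: RuCl2(H2IMes)(=CH-C6H4-2-O-i-Pr) (second-generation Hoveyda–Grubbs catalyst, 3 mol%), CH2Cl2, 40 °C, 12 h
Reagents that add atoms: none
Why: Olefin cross-metathesis of a styrene with a secondary allylic alcohol gives the E cross-product selectively under ruthenium carbene catalysis, the excess styrene only dimerises, and the carbinol centre of 4 is not touched.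

Step 3
Reactants: 2 4-acetyl-3-hydroxy-5-methoxyphenyl pivalate; 5 4-[(1E,3S)-3-hydroxybut-1-en-1-yl]phenyl acetate
Product: 6 4-acetyl-3-{[(2R,3E)-4-(4-acetoxyphenyl)but-3-en-2-yl]oxy}-5-methoxyphenyl pivalate
Conditions: PPh3 (1.5 equiv), DIAD (1.5 equiv), toluene, 0 °C to rt, 16 h
Reagents that add atoms: none
Why: Mitsunobu etherification displaces the alkoxyphosphonium ion by SN2 with inversion, so the (S)-alcohol becomes the (R)-aryl ether at the only free phenol of 2, and the electron-poor acetoxyphenyl group disfavours ionisation and SN2′ attack.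

Step 4
Reactants: 6 4-acetyl-3-{[(2R,3E)-4-(4-acetoxyphenyl)but-3-en-2-yl]oxy}-5-methoxyphenyl pivalate
Product: 8 4-acetyl-2-[(1R,2E)-1-(4-acetoxyphenyl)but-2-en-1-yl]-3-hydroxy-5-methoxyphenyl pivalate, via ortho-dienone 7 (not isolated)
Conditions: PhNEt2 (0.1 M), argon, 160 °C, 3 h
Reagents that add atoms: none
Why: Aromatic Claisen ([3,3]-sigmatropic) rearrangement through a chair transition state with the methyl group equatorial breaks the aromaticity of ring A to give ortho-dienone 7, forms the C–C bond on the allyl face that oxygen leaves so that the (R) C–O centre becomes the (R) diarylmethine centre with an E-alkene, and enolisation of 7 restores the arene; the acetyl group blocks the other ortho position, so only C3′ can be attacked.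

Step 5
Reactants: 9 3-phenylpropanal
Product: 11 (S)-1-phenylhex-5-en-3-ol, via borinate ester 10 (not isolated)
Conditions: (+)-Ipc2B(allyl) (the enantiomer made from (−)-α-pinene, 1.2 equiv, 1 M in pentane), Et2O, −78 °C, 2 h; then 3 M NaOH, 30% H2O2, 0 °C to rt
Reagents that add atoms: (+)-B-allyldiisopinocampheylborane, C=CCB([C@H]1C[C@H]2C[C@@H]([C@@H]1C)C2(C)C)[C@H]1C[C@H]2C[C@@H]([C@@H]1C)C2(C)C
Why: Brown asymmetric allylboration passes through a closed chair (Zimmerman–Traxler) transition state in which the (−)-α-pinene-derived isopinocampheyl groups direct allyl transfer to the Re face of the aldehyde, giving the (S)-homoallylic alcohol after oxidative cleavage of borinate 10.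

Step 6
Reactants: 8 4-acetyl-2-[(1R,2E)-1-(4-acetoxyphenyl)but-2-en-1-yl]-3-hydroxy-5-methoxyphenyl pivalate; 11 (S)-1-phenylhex-5-en-3-ol (3 equiv)
Product: 12 4-acetyl-2-[(1R,2E,5S)-1-(4-acetoxyphenyl)-5-hydroxy-7-phenylhept-2-en-1-yl]-3-hydroxy-5-methoxyphenyl pivalate
Conditions: RuCl2(H2IMes)(=CH-C6H4-2-O-i-Pr) (second-generation Hoveyda–Grubbs catalyst, 10 mol% in two portions), 1,4-benzoquinone (20 mol%), CH2Cl2, 40 °C, 24 h
Reagents that add atoms: none
Why: Olefin cross-metathesis exchanges the propenyl terminus of 8 for the homoallylic alcohol chain with loss of propene, the bulky diarylmethine group next to the new double bond favours the E-isomer, neither stereocentre takes part, and benzoquinone suppresses ruthenium hydride migration of the double bond.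

Step 7
Reactants: 12 4-acetyl-2-[(1R,2E,5S)-1-(4-acetoxyphenyl)-5-hydroxy-7-phenylhept-2-en-1-yl]-3-hydroxy-5-methoxyphenyl pivalate; 13 4-hydroxybenzaldehyde (3 equiv)
Product: 16 target, via deacylated ketone 14 (not isolated), via aldol adduct 15 (not isolated)
Conditions: KOH (50% aq, 20 equiv), EtOH, argon, rt, 48 h; then cold 1 M HCl to pH 5
Reagents that add atoms: none
Why: Hydroxide first saponifies the aryl acetate and pivalate and then drives the Claisen–Schmidt (crossed aldol) condensation of the methyl ketone with the non-enolisable aldehyde, E1cB dehydration of aldol 15 gives the E-enone as in the classical syntheses of polyhydroxychalcones from unprotected partners, and neither stereocentre is acidic under these conditions.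

## Compound list

1 | 1-(2,4-dihydroxy-6-methoxyphenyl)ethan-1-one | CC(=O)c1c(O)cc(O)cc1OC | starting material
2 | 4-acetyl-3-hydroxy-5-methoxyphenyl pivalate | CC(=O)c1c(O)cc(OC(=O)C(C)(C)C)cc1OC | intermediate
3 | 4-ethenylphenyl acetate (4-acetoxystyrene) | C=Cc1ccc(OC(C)=O)cc1 | starting material
4 | (S)-but-3-en-2-ol | C[C@H](O)C=C | starting material
5 | 4-[(1E,3S)-3-hydroxybut-1-en-1-yl]phenyl acetate | C[C@H](O)/C=C/c1ccc(OC(C)=O)cc1 | intermediate
6 | 4-acetyl-3-{[(2R,3E)-4-(4-acetoxyphenyl)but-3-en-2-yl]oxy}-5-methoxyphenyl pivalate | CC(=O)c1c(O[C@H](C)/C=C/c2ccc(OC(C)=O)cc2)cc(OC(=O)C(C)(C)C)cc1OC | intermediate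
7 | ortho-dienone, (6S)-2-acetyl-6-[(1S,2E)-1-(4-acetoxyphenyl)but-2-en-1-yl]-3-methoxy-5-(pivaloyloxy)cyclohexa-2,4-dien-1-one; formed in the flask; the side-chain centre has the same geometry as (1R) in 8, only the CIP ranking changes | CC(=O)C1=C(OC)C=C(OC(=O)C(C)(C)C)[C@H]([C@H](/C=C/C)c2ccc(OC(C)=O)cc2)C1=O | intermediate
8 | 4-acetyl-2-[(1R,2E)-1-(4-acetoxyphenyl)but-2-en-1-yl]-3-hydroxy-5-methoxyphenyl pivalate | CC(=O)c1c(O)c([C@H](/C=C/C)c2ccc(OC(C)=O)cc2)c(OC(=O)C(C)(C)C)cc1OC | intermediate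
9 | 3-phenylpropanal | O=CCCc1ccccc1 | starting material
10 | (3S)-1-phenylhex-5-en-3-yl diisopinocampheylborinate (Ipc groups of the (−)-α-pinene series); formed in the flask | C=CC[C@@H](OB([C@H]1C[C@H]2C[C@@H]([C@@H]1C)C2(C)C)[C@H]1C[C@H]2C[C@@H]([C@@H]1C)C2(C)C)CCc1ccccc1 | intermediate
11 | (S)-1-phenylhex-5-en-3-ol | C=CC[C@@H](O)CCc1ccccc1 | intermediate
12 | 4-acetyl-2-[(1R,2E,5S)-1-(4-acetoxyphenyl)-5-hydroxy-7-phenylhept-2-en-1-yl]-3-hydroxy-5-methoxyphenyl pivalate | CC(=O)c1c(O)c([C@H](/C=C/C[C@@H](O)CCc2ccccc2)c2ccc(OC(C)=O)cc2)c(OC(=O)C(C)(C)C)cc1OC | intermediate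
13 | 4-hydroxybenzaldehyde | O=Cc1ccc(O)cc1 | starting material
14 | 1-{2,4-dihydroxy-3-[(1R,2E,5S)-5-hydroxy-1-(4-hydroxyphenyl)-7-phenylhept-2-en-1-yl]-6-methoxyphenyl}ethan-1-one; formed in the flask | CC(=O)c1c(O)c([C@H](/C=C/C[C@@H](O)CCc2ccccc2)c2ccc(O)cc2)c(O)cc1OC | intermediate
15 | 1-{2,4-dihydroxy-3-[(1R,2E,5S)-5-hydroxy-1-(4-hydroxyphenyl)-7-phenylhept-2-en-1-yl]-6-methoxyphenyl}-3-hydroxy-3-(4-hydroxyphenyl)propan-1-one (both epimers at the new carbinol, lost on dehydration); formed in the flask | COc1cc(O)c([C@H](/C=C/C[C@@H](O)CCc2ccccc2)c2ccc(O)cc2)c(O)c1C(=O)CC(O)c1ccc(O)cc1 | intermediate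
16 | (2E)-1-{2,4-dihydroxy-3-[(1R,2E,5S)-5-hydroxy-1-(4-hydroxyphenyl)-7-phenylhept-2-en-1-yl]-6-methoxyphenyl}-3-(4-hydroxyphenyl)prop-2-en-1-one | COc1cc(O)c([C@H](/C=C/C[C@@H](O)CCc2ccccc2)c2ccc(O)cc2)c(O)c1C(=O)/C=C/c1ccc(O)cc1 | target

## Step count and risks

Total steps: 7. Longest linear sequence: 5 steps (steps 2, 3, 4, 6, 7; the sequence 1, 3, 4, 6, 7 is equally long).

**Step 4 (Claisen rearrangement).** Dienone 7 may undergo a Cope shift to C5′ (para product) before it enolises. Ether 6 may also ionise or eliminate to 1-arylbutadiene and 2, which would erode the ee. Lewis acids such as Eu(fod)3 are avoided because chelation of the dienone would favour the Cope shift.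

Fallback, setting out from 5 and coming back at 8: run the rearrangement on a symmetric ring from the unhindered para oxygen.
- Mitsunobu coupling of 5 with commercial 1-(2,4,6-trihydroxyphenyl)ethan-1-one at its only non-chelated 4-hydroxyl (PPh3, DIAD) gives 1-(4-{[(2R,3E)-4-(4-acetoxyphenyl)but-3-en-2-yl]oxy}-2,6-dihydroxyphenyl)ethan-1-one F1.
- In F1 the two ortho positions are equivalent and the para position carries the acetyl group. Heating (PhNEt2, 160 °C) therefore gives, through 4-acetyl-6-[(1S,2E)-1-(4-acetoxyphenyl)but-2-en-1-yl]-3,5-dihydroxycyclohexa-2,4-dien-1-one F2, only 1-{3-[(1R,2E)-1-(4-acetoxyphenyl)but-2-en-1-yl]-2,4,6-trihydroxyphenyl}ethan-1-one F3.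
- PivCl/Et3N acylates the non-chelated 4-hydroxyl to give 4-acetyl-2-[(1R,2E)-1-(4-acetoxyphenyl)but-2-en-1-yl]-3,5-dihydroxyphenyl pivalate F4.
- MeI/K2CO3 in acetone methylates the less hindered of the two remaining hydroxyls (the one next to C–H, not the one next to the side chain) and gives 8.

This costs two more steps and removes both the regiochemical and the para-migration risk.

**Step 7 (one-pot saponification and condensation).** The polyphenoxide of 14 and the phenoxide of 13 are both poor aldol partners, so conversion may stall.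

Fallback, setting out from 12 and coming back at 16: a protected, stepwise endgame.
- 12 is de-acylated separately (K2CO3, MeOH, rt) and 14 is isolated.
- MOMCl/i-Pr2NEt caps every hydroxyl except the chelated one to give 1-{2-hydroxy-6-methoxy-4-(methoxymethoxy)-3-[(1R,2E,5S)-5-(methoxymethoxy)-1-[4-(methoxymethoxy)phenyl]-7-phenylhept-2-en-1-yl]phenyl}ethan-1-one F5.
- KOH/EtOH condensation with commercial 4-(methoxymethoxy)benzaldehyde, which now involves only one phenoxide, gives the MOM-protected chalcone (2E)-1-{2-hydroxy-6-methoxy-4-(methoxymethoxy)-3-[(1R,2E,5S)-5-(methoxymethoxy)-1-[4-(methoxymethoxy)phenyl]-7-phenylhept-2-en-1-yl]phenyl}-3-[4-(methoxymethoxy)phenyl]prop-2-en-1-one F6.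
- HCl in MeOH at rt removes the four MOM groups and gives 16.

**Step 3 (Mitsunobu at the hydrogen-bonded, hindered phenol).** Coupling may be slow, and partial SN1 or SN2′ reaction would lower the ee of 6.

Fallback, setting out from 5 and coming back at 6: make the C–O bond through a π-allyl palladium complex.
- Mitsunobu inversion of 5 with the much more acidic 4-nitrobenzoic acid (PPh3, DIAD, THF, 0 °C) gives (2R,3E)-4-(4-acetoxyphenyl)but-3-en-2-yl 4-nitrobenzoate F7.
- F7 and phenol 2 with Pd(PPh3)4 (5 mol%, zerovalent palladium) and Cs2CO3 in THF at rt give 6. Ionisation (inversion) followed by outer-sphere attack of the phenoxide at the methyl-bearing allyl terminus (inversion, styrene conjugation kept) amounts to retention from F7. The reaction is stopped early to limit re-ionisation of 6.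

## Further compounds

F1 | step 4 | 1-(4-{[(2R,3E)-4-(4-acetoxyphenyl)but-3-en-2-yl]oxy}-2,6-dihydroxyphenyl)ethan-1-one | CC(=O)c1c(O)cc(O[C@H](C)/C=C/c2ccc(OC(C)=O)cc2)cc1O
F2 | step 4 | (6S)-4-acetyl-6-[(1S,2E)-1-(4-acetoxyphenyl)but-2-en-1-yl]-3,5-dihydroxycyclohexa-2,4-dien-1-one | CC(=O)C1=C(O)[C@H]([C@H](/C=C/C)c2ccc(OC(C)=O)cc2)C(=O)C=C1O
F3 | step 4 | 1-{3-[(1R,2E)-1-(4-acetoxyphenyl)but-2-en-1-yl]-2,4,6-trihydroxyphenyl}ethan-1-one | CC(=O)c1c(O)c([C@H](/C=C/C)c2ccc(OC(C)=O)cc2)c(O)cc1O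
F4 | step 4 | 4-acetyl-2-[(1R,2E)-1-(4-acetoxyphenyl)but-2-en-1-yl]-3,5-dihydroxyphenyl pivalate | CC(=O)c1c(O)c([C@H](/C=C/C)c2ccc(OC(C)=O)cc2)c(OC(=O)C(C)(C)C)cc1O
F5 | step 7 | 1-{2-hydroxy-6-methoxy-4-(methoxymethoxy)-3-[(1R,2E,5S)-5-(methoxymethoxy)-1-[4-(methoxymethoxy)phenyl]-7-phenylhept-2-en-1-yl]phenyl}ethan-1-one | CC(=O)c1c(O)c([C@H](/C=C/C[C@@H](OCOC)CCc2ccccc2)c2ccc(OCOC)cc2)c(OCOC)cc1OC
F6 | step 7 | (2E)-1-{2-hydroxy-6-methoxy-4-(methoxymethoxy)-3-[(1R,2E,5S)-5-(methoxymethoxy)-1-[4-(methoxymethoxy)phenyl]-7-phenylhept-2-en-1-yl]phenyl}-3-[4-(methoxymethoxy)phenyl]prop-2-en-1-one | COCOc1ccc(/C=C/C(=O)c2c(O)c([C@H](/C=C/C[C@@H](OCOC)CCc3ccccc3)c3ccc(OCOC)cc3)c(OCOC)cc2OC)cc1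
F7 | step 3 | (2R,3E)-4-(4-acetoxyphenyl)but-3-en-2-yl 4-nitrobenzoate | C[C@@H](OC(=O)c1ccc(cc1)[N+](=O)[O-])/C=C/c1ccc(OC(C)=O)cc1
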